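## Retrosynthetic overview
1. Target 12 is opened at the C2–O1 bond to give racemic benzylic alcohol 10. The pyran ring is closed last, through planar para-quinone methide 11 under a chiral phosphoric acid, so the only ring formed and the only stereocentre both come from the final step.
2. Alcohol 10 comes from ketone 9 by hydride addition, and 9 from diallyl ketone 8 by cross-metathesis (two allyl groups become prenyl).
3. Ketone 8 comes from triether 7 by one thermal triple Claisen rearrangement: O-prenyl becomes 1,1-dimethylallyl on ring A, and two O-allyl groups become C-allyl on ring B. The ethers are also the only phenol protection.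
4. Triether 7 comes from chalcone 6 by conjugate reduction, and 6 from aldehyde 2 plus ketone 4 by Claisen–Schmidt condensation.
5. Rings A and B are bought as 2,4-dihydroxybenzaldehyde 1 and 3,4-dihydroxyacetophenone 3.

Assumption: the sense of induction in step 8 must be found by experiment, so (R)-TRIP is written and its mirror image is used if the (2R)-flavan forms; prenyl bromide, allyl bromide and 2-methylbut-2-ene are bought and treated as reagents.

## Route

Step 1
Reactants: 1 2,4-dihydroxybenzaldehyde
Product: 2 2-hydroxy-4-[(3-methylbut-2-en-1-yl)oxy]benzaldehyde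
Conditions: prenyl bromide (1.05 equiv), K2CO3 (1.1 equiv), acetone, reflux, 5 h
Reagents that add atoms: prenyl bromide (1-bromo-3-methylbut-2-ene), CC(C)=CCBr
Why: Williamson etherification; the 2-OH is locked in a hydrogen bond to the aldehyde, so one equivalent of base and halide alkylates only the more acidic, free 4-OH; no stereocentre.

Step 2
Reactants: 3 3,4-dihydroxyacetophenone
Product: 4 1-[3,4-bis(allyloxy)phenyl]ethan-1-one
Conditions: allyl bromide (2.4 equiv), K2CO3 (3 equiv), DMF, 60 °C, 6 h
Reagents that add atoms: allyl bromide, C=CCBr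
Why: Double Williamson etherification; the allyl ethers are base-stable protection for steps 3 and 4 and the later carbon source for ring B, and plain allyl is preferred because neighbouring bis(1,1-dimethylallyl) catechol ethers are prone to Claisen/Diels–Alder cage formation; no stereocentre.

Step 3
Reactants: 2 2-hydroxy-4-[(3-methylbut-2-en-1-yl)oxy]benzaldehyde, 4 1-[3,4-bis(allyloxy)phenyl]ethan-1-one
Product: 6 (E)-1-[3,4-bis(allyloxy)phenyl]-3-{2-hydroxy-4-[(3-methylbut-2-en-1-yl)oxy]phenyl}prop-2-en-1-one, via aldol adduct 5 (not isolated)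
Conditions: KOH (50 % aq, 8 equiv), EtOH, rt, 48 h; AcOH to pH 6, 0 °C
Reagents that add atoms: none
Why: Claisen–Schmidt aldol condensation; the methyl ketone enolate adds to the aldehyde to give 5, E1cB loss of water gives the thermodynamic (E)-enone, aryl allyl and prenyl ethers are inert to KOH, and the weak-acid quench avoids flavylium formation.

Step 4
Reactants: 6 (E)-1-[3,4-bis(allyloxy)phenyl]-3-{2-hydroxy-4-[(3-methylbut-2-en-1-yl)oxy]phenyl}prop-2-en-1-one
Product: 7 1-[3,4-bis(allyloxy)phenyl]-3-{2-hydroxy-4-[(3-methylbut-2-en-1-yl)oxy]phenyl}propan-1-one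
Conditions: Cu(OAc)2·H2O (5 mol %), 1,2-bis(diphenylphosphino)benzene (5 mol %), (EtO)2MeSiH (3 equiv), t-BuOH (3 equiv), toluene, 0 °C to rt; aq. NaHCO3 work-up
Reagents that add atoms: none
Why: Copper hydride conjugate reduction (Stryker type); the soft phosphine-bound CuH delivers hydride only to the β-carbon of the polarised enone and t-BuOH turns the catalyst over, while the three isolated ether olefins, which rule out catalytic hydrogenation, stay untouched; no stereocentre.

Step 5
Reactants: 7 1-[3,4-bis(allyloxy)phenyl]-3-{2-hydroxy-4-[(3-methylbut-2-en-1-yl)oxy]phenyl}propan-1-one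
Product: 8 1-(2,5-diallyl-3,4-dihydroxyphenyl)-3-[2,4-dihydroxy-5-(2-methylbut-3-en-2-yl)phenyl]propan-1-one
Conditions: N,N-diethylaniline (0.1 molar, degassed), 2,6-di-tert-butyl-4-methylphenol (5 mol %), 200 °C, sealed tube, 4 h
Reagents that add atoms: none
Why: Triple aromatic Claisen rearrangement ([3,3] shift with re-aromatisation); each ring-B oxygen has only one free ortho carbon (C2' and C5'), the ring-A O-prenyl group inverts to the 1,1-dimethylallyl group at the less hindered ortho carbon para to the 2-OH, the three shifts are independent so no single intermediate builds up, and running it on the achiral ketone means no stereocentre is exposed to 200 °C.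

Step 6
Reactants: 8 1-(2,5-diallyl-3,4-dihydroxyphenyl)-3-[2,4-dihydroxy-5-(2-methylbut-3-en-2-yl)phenyl]propan-1-one
Product: 9 1-[3,4-dihydroxy-2,5-bis(3-methylbut-2-en-1-yl)phenyl]-3-[2,4-dihydroxy-5-(2-methylbut-3-en-2-yl)phenyl]propan-1-one
Conditions: second-generation Grubbs catalyst RuCl2(=CHPh)(H2IMes)(PCy3) (5 mol %), 2-methylbut-2-ene/CH2Cl2 1:1, 40 °C, sealed, 12 h
Reagents that add atoms: 2-methylbut-2-ene, CC=C(C)C
Why: Olefin cross-metathesis; the two unhindered ortho-allylphenol olefins exchange =CH2 for =C(CH3)2 in excess 2-methylbut-2-ene, a standard allyl-to-prenyl conversion that tolerates free phenols, while the ring-A vinyl group next to a quaternary carbon is too hindered to react; no stereocentre.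

Step 7
Reactants: 9 1-[3,4-dihydroxy-2,5-bis(3-methylbut-2-en-1-yl)phenyl]-3-[2,4-dihydroxy-5-(2-methylbut-3-en-2-yl)phenyl]propan-1-one
Product: 10 rac-1-[3,4-dihydroxy-2,5-bis(3-methylbut-2-en-1-yl)phenyl]-3-[2,4-dihydroxy-5-(2-methylbut-3-en-2-yl)phenyl]propan-1-ol
Conditions: NaBH4 (4 equiv), THF/EtOH 4:1, 0 °C to rt, 3 h; pH 7 phosphate buffer; crude product kept below 25 °C and used the same day
Reagents that add atoms: none
Why: Borohydride 1,2-reduction of the aryl ketone; olefins are inert, and the new carbinol centre is deliberately racemic because it is erased at the quinone methide stage of step 8.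

Step 8
Reactants: 10 rac-1-[3,4-dihydroxy-2,5-bis(3-methylbut-2-en-1-yl)phenyl]-3-[2,4-dihydroxy-5-(2-methylbut-3-en-2-yl)phenyl]propan-1-ol
Product: 12 4-[(2S)-7-hydroxy-6-(2-methylbut-3-en-2-yl)-3,4-dihydro-2H-chromen-2-yl]-3,6-bis(3-methylbut-2-en-1-yl)benzene-1,2-diol, via para-quinone methide 11 (not isolated)
Conditions: (R)-TRIP [(R)-3,3'-bis(2,4,6-triisopropylphenyl)-1,1'-binaphthyl-2,2'-diyl hydrogen phosphate] (5 mol %), 5 Å molecular sieves, toluene (0.02 molar), −20 °C, 24–48 h, argon
Reagents that add atoms: none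
Why: Proposed new method: enantioconvergent dehydrative C–O ring closure through a catalyst-bound para-quinone methide; the chiral phosphoric acid protonates the benzylic OH while its P=O takes up the 4'-OH proton, water leaves, and both enantiomers of 10 collapse to the same planar 3'-hydroxy-para-quinone methide 11, whose exocyclic C=C is held in one geometry because allylic strain turns the chain away from the 2'-prenyl group; the acid stays hydrogen-bonded to the C=O/3'-OH pair of 11 and its phosphoryl oxygen picks up the ring-A 2-OH, so the 6-exo-trig oxa-1,6-addition runs on one face inside the triisopropylphenyl pocket, forms the C2–O1 bond and the pyran ring, re-aromatises ring B and sets (2S); at −20 °C this acid is too weak to protonate the prenyl or 1,1-dimethylallyl olefins, the ring-A 4-OH cannot reach the electrophilic carbon, sieves remove water and high dilution suppresses intermolecular capture; the closest known reaction types are chiral-phosphoric-acid-catalysed 1,6-conjugate additions of carbon, sulfur and nitrogen nucleophiles to para-quinone methides made in situ from para-hydroxybenzyl alcohols, and the racemic acid-induced cyclisation of 1-(4-hydroxyaryl)-3-(2-hydroxyaryl)propan-1-ols to flavans; new here are the tethered phenol oxygen closing a 2-arylchroman, the monoalkyl catechol-type quinone methide, and the unprotected triply C5-substituted tetraphenol substrate.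

## Compound list
1 | 2,4-dihydroxybenzaldehyde | O=Cc1ccc(O)cc1O | starting material
2 | 2-hydroxy-4-[(3-methylbut-2-en-1-yl)oxy]benzaldehyde | O=Cc1ccc(OCC=C(C)C)cc1O | intermediate
3 | 3,4-dihydroxyacetophenone | CC(=O)c1ccc(O)c(O)c1 | starting material
4 | 1-[3,4-bis(allyloxy)phenyl]ethan-1-one | CC(=O)c1ccc(OCC=C)c(OCC=C)c1 | intermediate
5 | racemic aldol adduct, 1-[3,4-bis(allyloxy)phenyl]-3-hydroxy-3-{2-hydroxy-4-[(3-methylbut-2-en-1-yl)oxy]phenyl}propan-1-one | O=C(CC(O)c1ccc(OCC=C(C)C)cc1O)c1ccc(OCC=C)c(OCC=C)c1 | intermediate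
6 | (E)-1-[3,4-bis(allyloxy)phenyl]-3-{2-hydroxy-4-[(3-methylbut-2-en-1-yl)oxy]phenyl}prop-2-en-1-one | O=C(/C=C/c1ccc(OCC=C(C)C)cc1O)c1ccc(OCC=C)c(OCC=C)c1 | intermediate
7 | 1-[3,4-bis(allyloxy)phenyl]-3-{2-hydroxy-4-[(3-methylbut-2-en-1-yl)oxy]phenyl}propan-1-one | O=C(CCc1ccc(OCC=C(C)C)cc1O)c1ccc(OCC=C)c(OCC=C)c1 | intermediate
8 | 1-(2,5-diallyl-3,4-dihydroxyphenyl)-3-[2,4-dihydroxy-5-(2-methylbut-3-en-2-yl)phenyl]propan-1-one | O=C(CCc1cc(C(C)(C)C=C)c(O)cc1O)c1cc(CC=C)c(O)c(O)c1CC=C | intermediate
9 | 1-[3,4-dihydroxy-2,5-bis(3-methylbut-2-en-1-yl)phenyl]-3-[2,4-dihydroxy-5-(2-methylbut-3-en-2-yl)phenyl]propan-1-one | O=C(CCc1cc(C(C)(C)C=C)c(O)cc1O)c1cc(CC=C(C)C)c(O)c(O)c1CC=C(C)C | intermediate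
10 | rac-1-[3,4-dihydroxy-2,5-bis(3-methylbut-2-en-1-yl)phenyl]-3-[2,4-dihydroxy-5-(2-methylbut-3-en-2-yl)phenyl]propan-1-ol | OC(CCc1cc(C(C)(C)C=C)c(O)cc1O)c1cc(CC=C(C)C)c(O)c(O)c1CC=C(C)C | intermediate
11 | (E)-4-{3-[2,4-dihydroxy-5-(2-methylbut-3-en-2-yl)phenyl]propylidene}-2-hydroxy-3,6-bis(3-methylbut-2-en-1-yl)cyclohexa-2,5-dien-1-one | O=C1C(O)=C(CC=C(C)C)/C(=C/CCc2cc(C(C)(C)C=C)c(O)cc2O)C=C1CC=C(C)C | intermediate
12 | 4-[(2S)-7-hydroxy-6-(2-methylbut-3-en-2-yl)-3,4-dihydro-2H-chromen-2-yl]-3,6-bis(3-methylbut-2-en-1-yl)benzene-1,2-diol | C=CC(C)(C)c1cc2c(cc1O)O[C@H](c1cc(CC=C(C)C)c(O)c(O)c1CC=C(C)C)CC2 | target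

## Step count
Total step count: 8.
Longest linear sequence: 7 (step 1 or 2, then steps 3 to 8).

## Three steps most likely to fail

**Step 8 (the new step).** There are three risks:
- Low ee, if 11 closes outside the catalyst pocket.
- Loss of ee, if 12 re-ionises to 11 under the acid.
- Drift of 11 to its styrene or ortho-quinone tautomers.

The fallback is known chemistry and uses resolution instead of asymmetric catalysis. It sets out from 10. The ring is closed with an achiral acid (diphenyl phosphate (PhO)2P(O)OH, 5 mol %, CH2Cl2, 0 °C) to give the racemic flavan F1. The enantiomers are separated by preparative supercritical-fluid chromatography on an amylose tris(3,5-dimethylphenylcarbamate) phase. This gives 12, where the fallback rejoins the route, and the (2R)-flavan F2. F2 is re-racemised with the same acid at 40 °C through 11 and recycled.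

**Step 5 (triple Claisen rearrangement).** There are three risks:
- Ipso attack on the oxygen-bearing neighbour carbon of ring B, followed by an intramolecular Diels–Alder reaction with the second allyl ether, giving a cage.
- Partial migration on ring A to the carbon between the two oxygens.
- Thermal closure of the ortho-(1,1-dimethylallyl)phenol to a dihydrobenzofuran.

The fallback never places two allyl ethers side by side. It sets out from 3.
- The more acidic 4-OH is monoallylated (allyl bromide 1.0 equiv, NaHCO3, NaI, DMF, 40 °C) to 1-[4-(allyloxy)-3-hydroxyphenyl]ethan-1-one F3.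
- Heating (N,N-diethylaniline, 200 °C) gives 1-(3-allyl-4,5-dihydroxyphenyl)ethan-1-one F4.
- Its dianion (NaH 2.2 equiv, DMSO, allyl bromide 1.0 equiv) is alkylated at the more nucleophilic, less hindered 3-oxide to 1-[3-allyl-5-(allyloxy)-4-hydroxyphenyl]ethan-1-one F5.
- Condensation with 2 (KOH, EtOH) gives (E)-1-[3-allyl-5-(allyloxy)-4-hydroxyphenyl]-3-{2-hydroxy-4-[(3-methylbut-2-en-1-yl)oxy]phenyl}prop-2-en-1-one F6.
- Copper hydride conjugate reduction as in step 4 gives 1-[3-allyl-5-(allyloxy)-4-hydroxyphenyl]-3-{2-hydroxy-4-[(3-methylbut-2-en-1-yl)oxy]phenyl}propan-1-one F7.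
- Heating F7 moves its single ring-B allyl ether to C2', with no tethered dienophile present, and rearranges ring A as before. The fallback rejoins the route at 8.

**Step 7 (reduction to the labile alcohol).** There are three risks:
- Slow reduction of the hindered para-phenoxide ketone.
- Over-reduction to the 1,3-diarylpropane through a quinone methide.
- Premature racemic ring closure of 10 during work-up.

The fallback masks the phenols so that the carbinol cannot ionise. It sets out from 9.
- Peracetylation (Ac2O, pyridine, 4-(dimethylamino)pyridine, rt) gives the tetraacetate ketone F8.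
- Reduction with NaBH4/CeCl3·7H2O (THF/MeOH, −20 °C) gives the chromatographable tetraacetate alcohol F9.
- Brief methanolysis (K2CO3, MeOH, 0 °C, then pH 7 buffer) releases the phenols just before use. The fallback rejoins the route at 10.

## Further compounds
F1 | step 8 | racemic 4-[7-hydroxy-6-(2-methylbut-3-en-2-yl)-3,4-dihydro-2H-chromen-2-yl]-3,6-bis(3-methylbut-2-en-1-yl)benzene-1,2-diol | C=CC(C)(C)c1cc2c(cc1O)OC(c1cc(CC=C(C)C)c(O)c(O)c1CC=C(C)C)CC2
F2 | step 8 | 4-[(2R)-7-hydroxy-6-(2-methylbut-3-en-2-yl)-3,4-dihydro-2H-chromen-2-yl]-3,6-bis(3-methylbut-2-en-1-yl)benzene-1,2-diol | C=CC(C)(C)c1cc2c(cc1O)O[C@@H](c1cc(CC=C(C)C)c(O)c(O)c1CC=C(C)C)CC2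
F3 | step 5 | 1-[4-(allyloxy)-3-hydroxyphenyl]ethan-1-one | CC(=O)c1ccc(OCC=C)c(O)c1
F4 | step 5 | 1-(3-allyl-4,5-dihydroxyphenyl)ethan-1-one | CC(=O)c1cc(O)c(O)c(CC=C)c1
F5 | step 5 | 1-[3-allyl-5-(allyloxy)-4-hydroxyphenyl]ethan-1-one | CC(=O)c1cc(OCC=C)c(O)c(CC=C)c1
F6 | step 5 | (E)-1-[3-allyl-5-(allyloxy)-4-hydroxyphenyl]-3-{2-hydroxy-4-[(3-methylbut-2-en-1-yl)oxy]phenyl}prop-2-en-1-one | O=C(/C=C/c1ccc(OCC=C(C)C)cc1O)c1cc(OCC=C)c(O)c(CC=C)c1
F7 | step 5 | 1-[3-allyl-5-(allyloxy)-4-hydroxyphenyl]-3-{2-hydroxy-4-[(3-methylbut-2-en-1-yl)oxy]phenyl}propan-1-one | O=C(CCc1ccc(OCC=C(C)C)cc1O)c1cc(OCC=C)c(O)c(CC=C)c1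
F8 | step 7 | tetraacetate of ketone 9 | O=C(CCc1cc(C(C)(C)C=C)c(OC(C)=O)cc1OC(C)=O)c1cc(CC=C(C)C)c(OC(C)=O)c(OC(C)=O)c1CC=C(C)C
F9 | step 7 | racemic phenol tetraacetate of alcohol 10 | OC(CCc1cc(C(C)(C)C=C)c(OC(C)=O)cc1OC(C)=O)c1cc(CC=C(C)C)c(OC(C)=O)c(OC(C)=O)c1CC=C(C)C
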